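Saturday's flask ends with more tris adduct than Thursday's, 18 % against 2 %, and I want to know what that difference is worth for the two new flasks.

| setting | Thursday's | Saturday's | midnight | spring |
|---|---|---|---|---|
| substrate | 15 mM | 15 mM | 15 mM | 15 mM |
| coupling partner | 8.3 mM | 50 mM | 45.0 mM | 7.50 mM |
| remark | run made earlier | run made earlier |  |  |
| time |  |  | 3.0 h | 3.0 h |

| run | time / min | mono adduct / % | tris adduct / % |
|---|---|---|---|
| Thursday's | 10.0 | 1 | 4 |
| Thursday's | 25.0 | 0 | 0 |
| Thursday's | 50.0 | 1 | 1 |
| Thursday's | 120 | 0 | 2 |
| Saturday's | 10.0 | 2 | 7 |
| Saturday's | 25.0 | 4 | 13 |
| Saturday's | 50.0 | 0 | 16 |
| Saturday's | 120 | 1 | 18 |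

(scatter of a reading: 2 percentage points)



* which of these holds the largest part of the substrate at the end of midnight (bis adduct / tris adduct / substrate / mono adduct)
* which of these holds the largest part of the substrate at the end of spring (bis adduct / tris adduct / substrate / mono adduct)
* mono adduct at the end of midnight, in percent of the substrate charged

Saturday's tris adduct reads 16 % at 50.0 min and 18 % at 120 min, a step no bigger than the scatter of 2 percentage points, so I drop time and divide the last tris fraction by the equivalents of coupling partner charged, which gives the tris yield per equivalent, 5.40 % on Saturday's 3.33 equivalents. This gives me two ways to midnight's 3.00 equivalents. Saturday's yield gives 16.2 % of tris adduct, while Thursday's, 3.61 % on 0.553 equivalents, gives 10.8 %. They part, and I take Thursday's way to be the one that cheats, since its reading stands one standard deviation above zero and its charge lies further from midnight's than Saturday's does. I commit to Saturday's figure, which leaves 83.8 % of midnight's substrate outside the tris adduct, and I place bis adduct first. Saturday's last mono readings are 0 % and 1 %, so I take 1 % for midnight's mono adduct. In spring the coupling partner is the limiting reagent at 0.500 equivalents, and each substrate that reacts takes at least one, so I estimate a floor of 50.0 % on the substrate left.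

The forecast puts bis adduct first in midnight, substrate first in spring and mono adduct at 1 %, calling it “a short-lived intermediate that passes quickly to the bis adduct”.

The flask gives 0 % of mono adduct at the end of midnight, with bis adduct first there and substrate first in spring, under this scheme:

    coupling partner + bis adduct → tris adduct + released group (k = 0.0640 /M/s)
    substrate + coupling partner → mono adduct + released group (k = 0.930 /M/s)
    2 coupling partner → self-condensation product (k = 0.130 /M/s)
    mono adduct → side product (k = 0.00720 /s)
    coupling partner + mono adduct → bis adduct + released group (k = 0.310 /M/s)

Midnight ends with bis adduct at 21.2 % and tris adduct at 16.0 %, while side product, at 62.8 %, stands outside the four choices asked. The yield per equivalent gave 16.2 % for that tris adduct. Carried to the neighbour of midnight with 180 mM of coupling partner, 12.0 equivalents, it gives 64.8 % of tris adduct, and that flask holds 43.3 % of tris adduct.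

The numbers in the tables are simulated on assumed constants; noise was put on by code.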